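Numbering: terpenoid carbons as in aromadendrane (C1 O-bearing ring-fusion carbon, C4 quaternary C–Me, C5 ring-fusion CH, C6/C7 cyclopropane CH, C8/C9 CH2, C10 CHMe, C11 CMe2), C1′ the benzylic CH(Ph). The retrosynthesis cuts, in this order, the two Ar–CHO bonds, the C1–O ether bond, then C5–C6 and C7–C8 together, then C4–C5, C2–C3, C4–CH3 and C1′–Ph.
Enabling feature: the seven-membered ring C1–C10–C9–C8–C7–C6–C5 carries the cis-fused gem-dimethylcyclopropane on its C6–C7 edge, so this edge is 3,3-dimethylcyclopropene and the other five carbons are the vinylcyclopropane of a 1-(1-methylcyclopropyl)cyclopentene. A rhodium-catalysed (5+2) cycloaddition joins the two and leaves the C1=C10 alkene exactly where the ether oxygen and H-10 are still missing.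
Forward: the arene, C1′ and C4 come from a coumarin (Ph by asymmetric 1,4-addition, Me by enolate alkylation); lactol, Wittig extension and hydrogenation give a cyclopropyl ketone; an alkylidene carbene C–H insertion closes the five-membered ring and makes C4 quaternary; the (5+2) step adds the seven- and three-membered rings; acid closes the oxa-bridge; double formylation ends the route.
Stereochemistry: C1′ from the chiral rhodium catalyst, C4 from trans-alkylation next to C1′ and retentive C–H insertion, C5/C6/C7 from C4 in the cycloaddition, C1 and C10 from tether-controlled anti addition of O–H across C1=C10.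

Key step: step 11

Remark: the (S)-enantiomer of the bisphosphine in step 2 is assumed to deliver the 4S lactone by analogy with simple coumarins; should the sense be opposite, the antipodal ligand is used and nothing else changes.

Step 1
Reactants: 1 5,7-dihydroxy-2H-chromen-2-one
Product: 2 5,7-bis(methoxymethoxy)-2H-chromen-2-one
Conditions: MOMCl (2.5 equiv), iPr2NEt (3 equiv), CH2Cl2, 0 °C → rt
Reagents that add atoms: chloromethyl methyl ether COCCl
Why: Base-mediated O-alkylation (MOM ether formation) masks both phenols up to the acid step 12 and leaves the lactone intact; no stereocentre is involved.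

Step 2
Reactants: 2 5,7-bis(methoxymethoxy)-2H-chromen-2-one
Product: 3 (4S)-5,7-bis(methoxymethoxy)-4-phenylchroman-2-one
Conditions: PhB(OH)2 (5 equiv), Rh(acac)(C2H4)2 (3 mol %), (S)-SEGPHOS (3.3 mol %), 1,4-dioxane/H2O 10:1, 60 °C
Reagents that add atoms: phenylboronic acid OB(O)c1ccccc1
Why: Rhodium-catalysed asymmetric 1,4-addition of an arylboronic acid to a coumarin, a precedented substrate class, in which the phenyl–rhodium species bearing the chiral bisphosphine adds to one enantiotopic face of C4 of the lactone and so sets the benzylic stereocentre C1′ (S).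

Step 3
Reactants: 3 (4S)-5,7-bis(methoxymethoxy)-4-phenylchroman-2-one
Product: 4 (3R,4S)-5,7-bis(methoxymethoxy)-3-methyl-4-phenylchroman-2-one
Conditions: LiN(SiMe3)2 (1.05 equiv), THF, −78 °C; MeI (1.5 equiv), −78 → −40 °C
Reagents that add atoms: iodomethane CI
Why: Alkylation of the lithium lactone enolate with iodomethane anti to the pseudo-axial 4-phenyl group should give the 3,4-trans lactone and so set C4, and the same isomer is the thermodynamic one should the α-centre equilibrate.

Step 4
Reactants: 4 (3R,4S)-5,7-bis(methoxymethoxy)-3-methyl-4-phenylchroman-2-one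
Product: 5 (3R,4S)-5,7-bis(methoxymethoxy)-3-methyl-4-phenylchroman-2-ol
Conditions: iBu2AlH (1.1 equiv), CH2Cl2, −78 °C; aqueous potassium sodium tartrate
Reagents that add atoms: none
Why: Partial reduction of the lactone with iBu2AlH at low temperature stops at the tetrahedral aluminate and should give the lactol (both anomers, of no consequence) as a masked aldehyde, with C1′ and C4 untouched.

Step 5
Reactants: 6 methyltriphenylphosphonium bromide; 7 methyl 1-methylcyclopropane-1-carboxylate
Product: 9 1-(1-methylcyclopropyl)-2-(triphenyl-λ5-phosphanylidene)ethan-1-one, via methylenetriphenylphosphorane 8 (not isolated)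
Conditions: 6 (2.1 equiv), n-BuLi (2.0 equiv), THF, 0 °C; then 7 (1.0 equiv), 0 °C → reflux
Reagents that add atoms: none
Why: C-acylation of a phosphorus ylide by an ester, in which 8 adds to the ester carbonyl and the methoxide released deprotonates the acylphosphonium ion to the stabilised keto-ylide (the excess of 8 buffers the methanol formed); no stereocentre.

Step 6
Reactants: 5 (3R,4S)-5,7-bis(methoxymethoxy)-3-methyl-4-phenylchroman-2-ol; 9 1-(1-methylcyclopropyl)-2-(triphenyl-λ5-phosphanylidene)ethan-1-one
Product: 10 (2E,4S,5S)-5-[2-hydroxy-4,6-bis(methoxymethoxy)phenyl]-4-methyl-1-(1-methylcyclopropyl)-5-phenylpent-2-en-1-one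
Conditions: 9 (1.5 equiv), toluene, 80 °C
Reagents that add atoms: none
Why: Wittig olefination of the open hydroxy-aldehyde tautomer of lactol 5 with the stabilised ylide should give the E-enone under neutral conditions, which spare the epimerisable C4 centre and do not trigger oxa-Michael closure of the liberated phenol.

Step 7
Reactants: 10 (2E,4S,5S)-5-[2-hydroxy-4,6-bis(methoxymethoxy)phenyl]-4-methyl-1-(1-methylcyclopropyl)-5-phenylpent-2-en-1-one
Product: 11 (4S,5S)-5-[2-hydroxy-4,6-bis(methoxymethoxy)phenyl]-4-methyl-1-(1-methylcyclopropyl)-5-phenylpentan-1-one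
Conditions: H2 (1 atm), RhCl(PPh3)3 (5 mol %), benzene/EtOH 1:1, rt
Reagents that add atoms: none
Why: Homogeneous hydrogenation with RhCl(PPh3)3 saturates the disubstituted enone C=C and leaves the cyclopropyl ketone, the MOM ethers and the arenes untouched; no new stereocentre.

Step 8
Reactants: 11 (4S,5S)-5-[2-hydroxy-4,6-bis(methoxymethoxy)phenyl]-4-methyl-1-(1-methylcyclopropyl)-5-phenylpentan-1-one
Product: 13 2-{(S)-[(1S)-1-methyl-3-(1-methylcyclopropyl)cyclopent-2-en-1-yl](phenyl)methyl}-3,5-bis(methoxymethoxy)phenol, via alkylidene carbene 12 (not isolated)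
Conditions: Me3SiCHN2 (2.5 equiv), n-BuLi (2.4 equiv), THF (0.02 M), −78 °C → rt; sat. NH4Cl
Reagents that add atoms: trimethylsilyldiazomethane C[Si](C)(C)C=[N+]=[N-]
Why: Alkylidene carbene 1,5-C–H insertion, in which the lithiated silyldiazomethane adds to the ketone, Peterson-type loss of LiOSiMe3 and then N2 gives carbene 12, and 12 inserts into the tertiary C4–H bond with retention of configuration, so that the cyclopentene with the quaternary C4 stereocentre and the vinylcyclopropane unit forms in one operation (the phenol rides through as its lithium phenoxide, hence the excess reagent).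

Step 9
Reactants: 14 3-methylbut-2-enal
Product: 15 N′-[(1E)-3-methylbut-2-en-1-ylidene]-4-methylbenzenesulfonohydrazide
Conditions: TsNHNH2 (1.0 equiv), MeOH, 0 °C → rt
Reagents that add atoms: 4-methylbenzenesulfonohydrazide Cc1ccc(cc1)S(=O)(=O)NN
Why: Condensation of the enal with the sulfonyl hydrazide gives the tosylhydrazone needed for carbene generation; no stereocentre.

Step 10
Reactants: 15 N′-[(1E)-3-methylbut-2-en-1-ylidene]-4-methylbenzenesulfonohydrazide
Product: 17 3,3-dimethylcyclopropene, via 1-diazo-3-methylbut-2-ene 16 (not isolated)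
Conditions: NaOMe (1.1 equiv), diglyme, 160–180 °C, N2 sweep, product condensed at −78 °C
Reagents that add atoms: none
Why: Bamford–Stevens reaction, in which the sodium salt of 15 loses p-toluenesulfinate to the vinyl diazoalkane 16, which loses N2 to a vinylcarbene that closes to the cyclopropene, swept out of the hot mixture as it forms.

Step 11
Reactants: 13 2-{(S)-[(1S)-1-methyl-3-(1-methylcyclopropyl)cyclopent-2-en-1-yl](phenyl)methyl}-3,5-bis(methoxymethoxy)phenol; 17 3,3-dimethylcyclopropene
Product: 18 3,5-bis(methoxymethoxy)-2-{(S)-phenyl[(1aR,7S,7aR,7bR)-1,1,4,7-tetramethyl-1a,2,3,5,6,7,7a,7b-octahydro-1H-cyclopropa[e]azulen-7-yl]methyl}phenol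
Conditions: [Rh(C10H8)(C8H12)]SbF6 (10 mol %), 2,6-di-tert-butylpyridine (20 mol %), 17 (5 equiv, slow addition as a cold solution), ClCH2CH2Cl, 0 °C → rt, sealed vessel
Reagents that add atoms: none
Why: Proposed new method: cationic monovalent rhodium should bind the s-cis vinylcyclopropane of 13, cleave one of its two equivalent C10–CH2 bonds to an η3-allyl/σ-alkyl rhodacyclohexene, insert the strained π-bond of 17 syn at the allyl terminus C5 and close the ring by cyclopropyl–C8 reductive elimination, which forms C5–C6 and C7–C8 and leaves the C1=C10 alkene. The closest known reaction type is the rhodium-catalysed intermolecular (5+2) cycloaddition of 1-alkyl-vinylcyclopropanes with alkynes (alkenes so far take part only when tethered), and a cyclopropene should behave like an alkyne because insertion releases about half of its ring strain and because the resulting cyclopropyl–rhodium carbon, rich in s-character and unable to undergo β-hydride elimination, reductively eliminates where an ordinary alkyl group would not. The seven-membered ring closes as a formal [5+2] cycloaddition that is suprafacial on both partners, the three-membered ring of 17 being carried over intact as the cis-fused cyclopropane. C6 and C7 are set cis by the syn insertion, C5 by approach of rhodium and cyclopropene to the cyclopentene face anti to the bulky CH(Ph)Ar group on the neighbouring quaternary C4 (syn to its methyl group), and the C5/C6 relationship (H-5 trans to H-6) by an exo orientation in which CMe2 points away from the allyl–rhodium unit, the endo alternative driving a methyl group into the metallacycle. The step needs chemoselectivity for cycloaddition over rhodium-induced ring opening or oligomerisation of 17 and over acid-triggered addition of the phenol to the alkene, secured by the diene-ligated cationic catalyst, slow dosing of excess 17 at low temperature and a hindered pyridine as proton scavenger; regiochemistry is not an issue because 17 is C2v-symmetric.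

Step 12
Reactants: 18 3,5-bis(methoxymethoxy)-2-{(S)-phenyl[(1aR,7S,7aR,7bR)-1,1,4,7-tetramethyl-1a,2,3,5,6,7,7a,7b-octahydro-1H-cyclopropa[e]azulen-7-yl]methyl}phenol
Product: 20 3,5-bis-deformyl psiguadial A (the target without its two formyl groups), via triol 19 (not isolated)
Conditions: 3 M aq HCl/MeOH 1:10, 45 °C; evaporate; TsOH·H2O (20 mol %), CH2Cl2 (0.01 M), 0 °C → rt
Reagents that add atoms: none
Why: Acidic methanolysis removes both MOM acetals and Brønsted acid-catalysed intramolecular hydroalkoxylation (Markovnikov addition of a phenol to the tetrasubstituted alkene) then closes the seven-membered oxa-bridge, since protonation at C10 gives the tertiary C1 cation that only one of the two equivalent ortho-OH groups, held by C1′–C4 on the face of the five-membered ring opposite to C6, can reach, so that C1 is set by the tether and C10 by anti addition, the proton arriving on the alkene face opposite to the oxygen and to the CMe2 group of the cyclopropane.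

Step 13
Reactants: 20 3,5-bis-deformyl psiguadial A
Product: 21 psiguadial A
Conditions: Cl2CHOMe (6 equiv), TiCl4 (6 equiv), CH2Cl2, −78 → 0 °C; then ice/H2O
Reagents that add atoms: dichloromethyl methyl ether COC(Cl)Cl; water O
Why: Rieche formylation, in which TiCl4-activated dichloromethyl methyl ether substitutes the only two free aromatic positions, each ortho to a titanium phenoxide, and aqueous hydrolysis of the α-chloro ethers gives both aldehydes without touching a stereocentre.

Compound list
1 | 5,7-dihydroxy-2H-chromen-2-one (5,7-dihydroxycoumarin) | O=C1C=Cc2c(O)cc(O)cc2O1 | starting material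
2 | 5,7-bis(methoxymethoxy)-2H-chromen-2-one | O=C1C=Cc2c(OCOC)cc(OCOC)cc2O1 | intermediate
3 | (4S)-5,7-bis(methoxymethoxy)-4-phenylchroman-2-one | O=C1Oc2cc(OCOC)cc(OCOC)c2[C@H](c3ccccc3)C1 | intermediate
4 | (3R,4S)-5,7-bis(methoxymethoxy)-3-methyl-4-phenylchroman-2-one (3,4-trans) | O=C1Oc2cc(OCOC)cc(OCOC)c2[C@H](c3ccccc3)[C@H]1C | intermediate
5 | (3R,4S)-5,7-bis(methoxymethoxy)-3-methyl-4-phenylchroman-2-ol (3,4-trans, both anomers) | OC1Oc2cc(OCOC)cc(OCOC)c2[C@H](c3ccccc3)[C@H]1C | intermediate
6 | methyltriphenylphosphonium bromide | C[P+](c1ccccc1)(c1ccccc1)c1ccccc1.[Br-] | starting material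
7 | methyl 1-methylcyclopropane-1-carboxylate | COC(=O)C1(C)CC1 | starting material
8 | methylenetriphenylphosphorane | C=P(c1ccccc1)(c1ccccc1)c1ccccc1 | intermediate (not isolated)
9 | 1-(1-methylcyclopropyl)-2-(triphenyl-λ5-phosphanylidene)ethan-1-one | CC1(CC1)C(=O)C=P(c1ccccc1)(c1ccccc1)c1ccccc1 | intermediate
10 | (2E,4S,5S)-5-[2-hydroxy-4,6-bis(methoxymethoxy)phenyl]-4-methyl-1-(1-methylcyclopropyl)-5-phenylpent-2-en-1-one | CC1(CC1)C(=O)/C=C/[C@H](C)[C@@H](c2ccccc2)c2c(O)cc(OCOC)cc2OCOC | intermediate
11 | (4S,5S)-5-[2-hydroxy-4,6-bis(methoxymethoxy)phenyl]-4-methyl-1-(1-methylcyclopropyl)-5-phenylpentan-1-one | CC1(CC1)C(=O)CC[C@H](C)[C@@H](c2ccccc2)c2c(O)cc(OCOC)cc2OCOC | intermediate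
12 | alkylidene carbene of 11 (C=O replaced by C=C with a divalent terminal carbon) | [C]=C(CC[C@H](C)[C@@H](c2ccccc2)c2c(O)cc(OCOC)cc2OCOC)C1(C)CC1 | intermediate (not isolated)
13 | 2-{(S)-[(1S)-1-methyl-3-(1-methylcyclopropyl)cyclopent-2-en-1-yl](phenyl)methyl}-3,5-bis(methoxymethoxy)phenol | CC1(CC1)C2=C[C@](C)(CC2)[C@@H](c3ccccc3)c3c(O)cc(OCOC)cc3OCOC | intermediate
14 | 3-methylbut-2-enal | CC(C)=CC=O | starting material
15 | N′-[(1E)-3-methylbut-2-en-1-ylidene]-4-methylbenzenesulfonohydrazide | CC(C)=C/C=N/NS(=O)(=O)c1ccc(C)cc1 | intermediate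
16 | 1-diazo-3-methylbut-2-ene | CC(C)=CC=[N+]=[N-] | intermediate (not isolated)
17 | 3,3-dimethylcyclopropene | CC1(C)C=C1 | intermediate
18 | 3,5-bis(methoxymethoxy)-2-{(S)-phenyl[(1aR,7S,7aR,7bR)-1,1,4,7-tetramethyl-1a,2,3,5,6,7,7a,7b-octahydro-1H-cyclopropa[e]azulen-7-yl]methyl}phenol | CC1=C2CC[C@@](C)([C@H]2[C@H]3[C@@H](CC1)C3(C)C)[C@@H](c4ccccc4)c4c(O)cc(OCOC)cc4OCOC | intermediate
19 | 2-{(S)-phenyl[(1aR,7S,7aR,7bR)-1,1,4,7-tetramethyl-1a,2,3,5,6,7,7a,7b-octahydro-1H-cyclopropa[e]azulen-7-yl]methyl}benzene-1,3,5-triol | CC1=C2CC[C@@](C)([C@H]2[C@H]3[C@@H](CC1)C3(C)C)[C@@H](c4ccccc4)c4c(O)cc(O)cc4O | intermediate (not isolated)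
20 | 3,5-bis-deformyl psiguadial A (bridged aryl ether, all seven stereocentres as in 21) | C[C@H]1CC[C@@H]2[C@H]([C@@H]3[C@]4(C)CC[C@@]31Oc1cc(O)cc(O)c1[C@@H]4c1ccccc1)C2(C)C | intermediate
21 | psiguadial A | C[C@H]1CC[C@@H]2[C@H]([C@@H]3[C@]4(C)CC[C@@]31Oc1c(C=O)c(O)c(C=O)c(O)c1[C@@H]4c1ccccc1)C2(C)C | target

Total step count: 13. Longest linear sequence: 10 steps (1, 2, 3, 4, 6, 7, 8, 11, 12, 13).

Steps most likely to fail: 11, 12 and 13.

Step 11 carries the proposed new method. Several processes may defeat it: ring opening of the cyclopropene at rhodium to a vinylcarbene with oligomerisation, binding of the cationic rhodium by the electron-rich arene, β-hydride elimination from C8 in place of reductive elimination, or acid-triggered addition of the free phenol to the vinylcyclopropane alkene. The fallback uses known chemistry, sets out from 13 and comes back to the route at 19. MOM protection of the phenol (MOMCl, iPr2NEt) should give the tris-MOM ether of 13 F1. A rhodium-catalysed (5+2) cycloaddition of F1 with methyl propiolate ([Rh(CO)2Cl]2, ClCH2CH2Cl, 80 °C; alkynes are the established partners) should give the hexahydroazulene dienoate F2, with the ester expected on C7, remote from the hindered C5 terminus. Diphenylsulfonium isopropylide (from diphenyl(propan-2-yl)sulfonium tetrafluoroborate and LiN(iPr)2, DME, −70 °C; Corey–Chaykovsky-type isopropylidene transfer) should add to the enoate β-carbon C6 from the face anti to C4 and close the gem-dimethylcyclopropane, giving the cyclopropane ester F3. Hydrolysis (LiOH, THF/MeOH/H2O, heat) should give the cyclopropanecarboxylic acid F4. Barton reductive decarboxylation (thiohydroxamate ester, t-BuSH, hν) should give the tris-MOM ether of 19 F5, the cis ring fusion at C7 being the only unstrained outcome of hydrogen transfer to the cyclopropyl radical. The first stage of step 12 then turns F5 into triol 19.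

Step 12 may fail by protonation of C10 from the wrong face (poor facial selectivity), by hydride shift from C5 to the C1 cation followed by opening of the cyclopropylcarbinyl cation, or by alkylation of the phloroglucinol ring by formaldehyde equivalents released from the MOM groups. The fallback sets out from 18 and comes back at 20. A Wacker-type oxidative cyclisation of the free phenol onto the alkene with divalent palladium (Pd(OCOCF3)2, pyridine, Na2CO3, O2, toluene, 80 °C) should form the C1–O bond with β-hydride elimination into the C10 methyl group and give the exocyclic-methylene bridged ether F6. Hydrogenation (H2, palladium on carbon, EtOAc) from the face opposite to the aryl ether bridge and the cyclopropane CMe2 group should then set C10 and give the bis-MOM ether of 20 F7, and HCl in MeOH should remove the MOM groups to give 20.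

Step 13 may fail by ionisation of the tertiary alkyl aryl ether or opening of the cyclopropane under TiCl4 and HCl, or by an incomplete second formylation. The fallback reverses the order of events, sets out from 19 (isolated after the methanolysis stage of step 12) and comes back at 21. Vilsmeier–Haack diformylation of the triol (POCl3, DMF, MeCN, 0 °C → rt; aqueous NaOAc) should give the diformyl triol F8. The ring is then closed last with a Brønsted acid (TsOH·H2O in CH2Cl2 or (CF3)2CHOH), the formyl-flanked phenol trapping the C1 cation reversibly, so that no Lewis acid ever meets the ether and 21 is reached directly.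

Further compounds
F1 | step 11 | 1-{(S)-[(1S)-1-methyl-3-(1-methylcyclopropyl)cyclopent-2-en-1-yl](phenyl)methyl}-2,4,6-tris(methoxymethoxy)benzene (tris-MOM ether of 13) | CC1(CC1)C2=C[C@](C)(CC2)[C@@H](c3ccccc3)c3c(OCOC)cc(OCOC)cc3OCOC
F2 | step 11 | methyl (1S,8aR)-1,4-dimethyl-1-{(S)-phenyl[2,4,6-tris(methoxymethoxy)phenyl]methyl}-1,2,3,5,6,8a-hexahydroazulene-7-carboxylate | CC1=C2CC[C@@](C)([C@H]2C=C(CC1)C(=O)OC)[C@@H](c3ccccc3)c3c(OCOC)cc(OCOC)cc3OCOC
F3 | step 11 | methyl ester at C7 (ring-fusion cyclopropane carbon) of the tris-MOM ether of 19, cyclopropane cis-fused and anti to C4 | CC1=C2CC[C@@](C)([C@H]2[C@H]3[C@](CC1)(C(=O)OC)C3(C)C)[C@@H](c4ccccc4)c4c(OCOC)cc(OCOC)cc4OCOC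
F4 | step 11 | carboxylic acid corresponding to ester F3 | CC1=C2CC[C@@](C)([C@H]2[C@H]3[C@](CC1)(C(=O)O)C3(C)C)[C@@H](c4ccccc4)c4c(OCOC)cc(OCOC)cc4OCOC
F5 | step 11 | tris-MOM ether of 19 | CC1=C2CC[C@@](C)([C@H]2[C@H]3[C@@H](CC1)C3(C)C)[C@@H](c4ccccc4)c4c(OCOC)cc(OCOC)cc4OCOC
F6 | step 12 | bis-MOM ether of 20 with an exocyclic methylene at C10 in place of CH–CH3 | C=C1CC[C@@H]2[C@H]([C@@H]3[C@]4(C)CC[C@@]31Oc1cc(OCOC)cc(OCOC)c1[C@@H]4c1ccccc1)C2(C)C
F7 | step 12 | bis-MOM ether of 20 | C[C@H]1CC[C@@H]2[C@H]([C@@H]3[C@]4(C)CC[C@@]31Oc1cc(OCOC)cc(OCOC)c1[C@@H]4c1ccccc1)C2(C)C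
F8 | step 13 | 2,4-diformyl derivative of triol 19 (2,4,6-trihydroxy-5-substituted benzene-1,3-dicarbaldehyde) | CC1=C2CC[C@@](C)([C@H]2[C@H]3[C@@H](CC1)C3(C)C)[C@@H](c4ccccc4)c4c(O)c(C=O)c(O)c(C=O)c4O
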